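**Retrosynthetic overview**
1. Target ⇐ one fluoride step that removes a TBS ether (C18–O) and a 2-(trimethylsilyl)ethyl ester (C15) ⇐ angeloylation of the C3 alcohol of the bicyclic core with angelic acid.
2. Bicyclic core ⇐ acyclic (R,R)-epoxy triene carrying a (Z)-2-substituted allylsilane; ring A and then ring B close in one MeAlCl2-triggered, epoxide-initiated, allylsilane-terminated cation–olefin cascade.
3. Allylsilane ⇐ (Z)-alkenyl chloride + Me3SiCH2ZnCl ⇐ late trans-selective Negishi union of fragment A (C1–C7, C18–C20; epoxy alkyl iodide) with fragment B (C8, C9, C11–C16; 1,1-dichloroalkene dienoate).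
4. Fragment A ⇐ B-alkyl Suzuki coupling of (E)-5-chloro-2-iodopent-2-ene with hydroborated (E)-2-methylpenta-2,4-dien-1-ol, then Sharpless epoxidation (D-(−)-diethyl tartrate), silylation, Finkelstein exchange.
5. Fragment B ⇐ syn-carbocupration of 2-(trimethylsilyl)ethyl but-2-ynoate with a 2-(1,3-dioxolan-2-yl)ethylcopper reagent, acetal hydrolysis, dichloro-olefination.

Assumption: the target is taken exactly as the SMILES encodes it, i.e. the ent-labdane with (1R,4aS,5S,6R,8aS) configuration on the decalin, C3–O and C4–CH2OH both equatorial; labdane numbering (C1–C20) is used for positions.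

**Step 1**
Reactants: 1 pent-3-yn-1-ol
Product: 2 5-chloropent-2-yne
Conditions: PPh3, N-chlorosuccinimide, CH2Cl2, 0 °C → rt
Reagents that add atoms: N-chlorosuccinimide, ClN1C(=O)CCC1=O
Why: Appel-type chlorination in which chloride displaces the alkoxyphosphonium at the primary carbon by SN2, the internal alkyne being inert and no stereocentre involved.

**Step 2**
Reactants: 2 5-chloropent-2-yne
Product: 4 (2E)-5-chloro-2-iodopent-2-ene, via alkenylzirconocene chloride 3 (not isolated)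
Conditions: Cp2Zr(H)Cl (1.8 equiv), THF, rt → 45 °C; then I2, 0 °C
Reagents that add atoms: iodine, II
Why: Schwartz hydrozirconation is a syn addition that, after equilibration with excess Cp2Zr(H)Cl, puts zirconium on the less hindered methyl-bearing carbon (about 10:1 or better), and iodinolysis with retention fixes the (E)-iodoalkene while the alkyl chloride is untouched.

**Step 3**
Reactants: 5 prop-2-enal (acrolein)
Product: 6 ethyl (2E)-2-methylpenta-2,4-dienoate
Conditions: ethyl 2-(triphenylphosphoranylidene)propanoate, CH2Cl2 (BHT), 0 °C → rt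
Reagents that add atoms: ethyl 2-(triphenylphosphoranylidene)propanoate, CCOC(=O)C(C)=P(c1ccccc1)(c1ccccc1)c1ccccc1
Why: Wittig olefination with a stabilised α-branched ylide attacks only the aldehyde and gives the (E)-2-methyl-2-enoate (typically ≥95:5).

**Step 4**
Reactants: 6 ethyl (2E)-2-methylpenta-2,4-dienoate
Product: 7 (2E)-2-methylpenta-2,4-dien-1-ol
Conditions: i-Bu2AlH (2.2 equiv), CH2Cl2, −78 °C; aq. sodium potassium tartrate
Reagents that add atoms: none
Why: i-Bu2AlH gives clean 1,2-reduction of the dienoate to the allylic alcohol at low temperature without touching the diene or its geometry (ester reduction).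

**Step 5**
Reactants: 7 (2E)-2-methylpenta-2,4-dien-1-ol; 4 (2E)-5-chloro-2-iodopent-2-ene
Product: 9 (2E,6E)-9-chloro-2,6-dimethylnona-2,6-dien-1-ol, via B-alkyl-9-BBN 8 (not isolated)
Conditions: 9-BBN (2.1 equiv), THF, 0 °C → rt; then 4, Pd(dppf)Cl2 (5 mol %), AsPh3, Cs2CO3, DMF–H2O, rt
Reagents that add atoms: none
Why: 9-BBN caps the hydroxyl as a borinate and hydroborates only the terminal carbon of the monosubstituted diene end, and the homoallylic borane then undergoes B-alkyl Suzuki–Miyaura coupling with the iodoalkene with retention of its (E) geometry, the primary alkyl chloride being inert to the palladium catalyst.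

**Step 6**
Reactants: 9 (2E,6E)-9-chloro-2,6-dimethylnona-2,6-dien-1-ol
Product: 10 {(2R,3R)-3-[(3E)-6-chloro-3-methylhex-3-en-1-yl]-2-methyloxiran-2-yl}methanol
Conditions: Ti(Oi-Pr)4 (10 mol %), D-(−)-diethyl tartrate (12 mol %), t-BuOOH, 4 Å molecular sieves, CH2Cl2, −20 °C
Reagents that add atoms: tert-butyl hydroperoxide, CC(C)(C)OO
Why: Sharpless asymmetric epoxidation is hydroxyl-directed, so only the 2,3-alkene reacts, and D-(−)-diethyl tartrate delivers oxygen to the face that gives the (2R,3R)-epoxide (≥94% ee expected for an (E)-2-methylalk-2-en-1-ol), which fixes the absolute configuration of the whole route.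

**Step 7**
Reactants: 10 {(2R,3R)-3-[(3E)-6-chloro-3-methylhex-3-en-1-yl]-2-methyloxiran-2-yl}methanol
Product: 11 tert-butyl({(2R,3R)-3-[(3E)-6-chloro-3-methylhex-3-en-1-yl]-2-methyloxiran-2-yl}methoxy)dimethylsilane
Conditions: TBSCl, imidazole, DMF, rt
Reagents that add atoms: tert-butyldimethylsilyl chloride, CC(C)(C)[Si](C)(C)Cl
Why: Silyl ether formation at the primary alcohol under imidazole buffering leaves the epoxide intact and gives a non-participating, Lewis-acid-tolerant group next to the future C4.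

**Step 8**
Reactants: 11 tert-butyl({(2R,3R)-3-[(3E)-6-chloro-3-methylhex-3-en-1-yl]-2-methyloxiran-2-yl}methoxy)dimethylsilane
Product: 12 tert-butyl({(2R,3R)-3-[(3E)-6-iodo-3-methylhex-3-en-1-yl]-2-methyloxiran-2-yl}methoxy)dimethylsilane
Conditions: NaI, NaHCO3, 2-butanone, 70 °C
Reagents that add atoms: sodium iodide, [Na+].[I-]
Why: Finkelstein exchange (SN2) at the unhindered primary chloride under neutral, buffered conditions gives the iodide needed for zinc insertion without opening the epoxide.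

**Step 9**
Reactants: 13 but-2-ynoic acid; 14 2-(trimethylsilyl)ethanol
Product: 15 2-(trimethylsilyl)ethyl but-2-ynoate
Conditions: DCC, DMAP (5 mol %), CH2Cl2, 0 °C → rt
Reagents that add atoms: none
Why: Steglich esterification at 0 °C acylates the primary alcohol with the acetylenic acid without conjugate addition to the triple bond.

**Step 10**
Reactants: 16 2-(2-bromoethyl)-1,3-dioxolane; 15 2-(trimethylsilyl)ethyl but-2-ynoate
Product: 19 2-(trimethylsilyl)ethyl (2E)-5-(1,3-dioxolan-2-yl)-3-methylpent-2-enoate, via Grignard reagent 17 (not isolated), via alkylcopper 18 (not isolated)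
Conditions: Mg, THF, 25 °C; CuBr·SMe2 (1.0 equiv), −45 °C; 15, THF, −78 °C; aq. NH4Cl at −78 °C
Reagents that add atoms: none
Why: Conjugate addition to an acetylenic ester by syn-carbocupration at −78 °C followed by cold protonation with retention puts the new alkyl group trans to the ester, i.e. the (E)-3-methyl-2-enoate.

**Step 11**
Reactants: 19 2-(trimethylsilyl)ethyl (2E)-5-(1,3-dioxolan-2-yl)-3-methylpent-2-enoate
Product: 20 2-(trimethylsilyl)ethyl (2E)-3-methyl-6-oxohex-2-enoate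
Conditions: 2 M HCl, THF, rt
Reagents that add atoms: water, O
Why: Acid-catalysed acetal hydrolysis frees the aldehyde while the silylethyl ester and the trisubstituted enoate are stable to dilute aqueous acid.

**Step 12**
Reactants: 20 2-(trimethylsilyl)ethyl (2E)-3-methyl-6-oxohex-2-enoate
Product: 21 2-(trimethylsilyl)ethyl (2E)-7,7-dichloro-3-methylhepta-2,6-dienoate
Conditions: PPh3 (4 equiv), BrCCl3 (2 equiv), CH3CN, 0 °C → rt
Reagents that add atoms: bromotrichloromethane, ClC(Cl)(Cl)Br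
Why: Ramirez-type dichloro-olefination, in which PPh3 and BrCCl3 generate Ph3P=CCl2 that converts the aldehyde into the 1,1-dichloroalkene by a Wittig reaction and leaves the enoate alone.

**Step 13**
Reactants: 12 tert-butyl({(2R,3R)-3-[(3E)-6-iodo-3-methylhex-3-en-1-yl]-2-methyloxiran-2-yl}methoxy)dimethylsilane; 21 2-(trimethylsilyl)ethyl (2E)-7,7-dichloro-3-methylhepta-2,6-dienoate
Product: 23 2-(trimethylsilyl)ethyl (2E,6Z,10E)-13-[(2R,3R)-3-({[tert-butyl(dimethyl)silyl]oxy}methyl)-3-methyloxiran-2-yl]-7-chloro-3,11-dimethyltrideca-2,6,10-trienoate, via alkylzinc iodide 22 (not isolated)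
Conditions: Zn dust, LiCl, THF, 25 °C; then 21, PdCl2(DPEphos) (5 mol %), THF–DMF, 23–45 °C
Reagents that add atoms: none
Why: LiCl-assisted zinc insertion gives an ester- and epoxide-tolerant alkylzinc, and the Negishi coupling with the 1,1-dichloroalkene under the wide-bite-angle DPEphos catalyst replaces only the less hindered chlorine trans to the alkyl chain (trans-selective mono-alkylation), so C7 ends anti to C11 and a (Z)-alkenyl chloride remains.

**Step 14**
Reactants: 23 2-(trimethylsilyl)ethyl (2E,6Z,10E)-13-[(2R,3R)-3-({[tert-butyl(dimethyl)silyl]oxy}methyl)-3-methyloxiran-2-yl]-7-chloro-3,11-dimethyltrideca-2,6,10-trienoate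
Product: 24 2-(trimethylsilyl)ethyl (2E,6Z,10E)-13-[(2R,3R)-3-({[tert-butyl(dimethyl)silyl]oxy}methyl)-3-methyloxiran-2-yl]-3,11-dimethyl-7-[(trimethylsilyl)methyl]trideca-2,6,10-trienoate
Conditions: Me3SiCH2MgCl, ZnCl2, THF, 0 °C (gives Me3SiCH2ZnCl); Pd(P(t-Bu)3)2 (5 mol %), THF–NMP, 45 °C
Reagents that add atoms: (trimethylsilyl)methylmagnesium chloride, C[Si](C)(C)C[Mg]Cl
Why: A second Negishi coupling with the bulky electron-rich Pd(P(t-Bu)3)2 catalyst activates the hindered alkenyl chloride and couples it with the β-hydride-free Me3SiCH2ZnCl with retention of configuration, giving the (Z)-2-substituted allylsilane in the presence of the epoxide and the ester.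

**Step 15**
Reactants: 24 2-(trimethylsilyl)ethyl (2E,6Z,10E)-13-[(2R,3R)-3-({[tert-butyl(dimethyl)silyl]oxy}methyl)-3-methyloxiran-2-yl]-3,11-dimethyl-7-[(trimethylsilyl)methyl]trideca-2,6,10-trienoate
Product: 25 2-(trimethylsilyl)ethyl (2E)-5-[(1R,4aS,5S,6R,8aS)-5-({[tert-butyl(dimethyl)silyl]oxy}methyl)-6-hydroxy-5,8a-dimethyl-2-methylidenedecahydronaphthalen-1-yl]-3-methylpent-2-enoate
Conditions: MeAlCl2 (3 equiv), CH2Cl2, −78 °C, 1 h; Et3N, MeOH–H2O quench
Reagents that add atoms: none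
Why: Epoxide-initiated, allylsilane-terminated cation–olefin bicyclisation in which the (E)-C5=C10 alkene opens the MeAlCl2-activated epoxide with inversion at C4 and loss of Me3Si gives only the exocyclic C8=C17 alkene, the chair–chair transition state turning the (R,R)-epoxide and the two alkene geometries into the trans-decalin with equatorial C3–OH, equatorial C4–CH2OTBS (the former (E) substituent), axial C4–CH3 and equatorial C9 side chain, i.e. all five stereocentres of the target.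

**Step 16**
Reactants: 25 2-(trimethylsilyl)ethyl (2E)-5-[(1R,4aS,5S,6R,8aS)-5-({[tert-butyl(dimethyl)silyl]oxy}methyl)-6-hydroxy-5,8a-dimethyl-2-methylidenedecahydronaphthalen-1-yl]-3-methylpent-2-enoate; 26 (2Z)-2-methylbut-2-enoic acid (angelic acid)
Product: 28 2-(trimethylsilyl)ethyl (2E)-5-[(1R,4aS,5S,6R,8aS)-5-({[tert-butyl(dimethyl)silyl]oxy}methyl)-5,8a-dimethyl-2-methylidene-6-{[(2Z)-2-methylbut-2-enoyl]oxy}decahydronaphthalen-1-yl]-3-methylpent-2-enoate, via mixed anhydride 27 (not isolated)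
Conditions: 26, 2,4,6-trichlorobenzoyl chloride, Et3N, toluene, rt; then 25, toluene, 80 °C
Reagents that add atoms: none
Why: Yamaguchi-type esterification in which the mixed anhydride is attacked by the hindered equatorial alcohol at the less hindered angeloyl carbonyl without a nucleophilic catalyst, conditions that keep the (Z) geometry of the angelate instead of isomerising it to the tiglate.

**Step 17**
Reactants: 28 2-(trimethylsilyl)ethyl (2E)-5-[(1R,4aS,5S,6R,8aS)-5-({[tert-butyl(dimethyl)silyl]oxy}methyl)-5,8a-dimethyl-2-methylidene-6-{[(2Z)-2-methylbut-2-enoyl]oxy}decahydronaphthalen-1-yl]-3-methylpent-2-enoate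
Product: 29 (2E)-5-[(1R,4aS,5S,6R,8aS)-5-(hydroxymethyl)-5,8a-dimethyl-2-methylidene-6-{[(2Z)-2-methylbut-2-enoyl]oxy}decahydronaphthalen-1-yl]-3-methylpent-2-enoic acid
Conditions: Bu4NF (5 equiv), AcOH (3 equiv), THF, 0 °C → rt; pH 5 buffer work-up
Reagents that add atoms: none
Why: Fluoride-mediated desilylation cleaves the primary TBS ether and fragments the 2-(trimethylsilyl)ethyl ester (ethene and Me3SiF) in one operation, and the acetic acid buffer keeps the medium near neutral so that the angelate neither migrates to the freed C18 hydroxyl nor is hydrolysed.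

**Compound list**
1 | pent-3-yn-1-ol | CC#CCCO | starting material
2 | 5-chloropent-2-yne | CC#CCCCl | intermediate
3 | chlorobis(cyclopentadienyl)[(2E)-5-chloropent-2-en-2-yl]zirconium | Cl[Zr](C1C=CC=C1)(C1C=CC=C1)/C(C)=C/CCCl | intermediate
4 | (2E)-5-chloro-2-iodopent-2-ene | I/C(C)=C/CCCl | intermediate
5 | prop-2-enal (acrolein) | C=CC=O | starting material
6 | ethyl (2E)-2-methylpenta-2,4-dienoate | CCOC(=O)/C(C)=C/C=C | intermediate
7 | (2E)-2-methylpenta-2,4-dien-1-ol | OC/C(C)=C/C=C | intermediate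
8 | 9-[(3E)-5-(9-borabicyclo[3.3.1]nonan-9-yloxy)-4-methylpent-3-en-1-yl]-9-borabicyclo[3.3.1]nonane | C1CCC2CCCC1B2OC/C(C)=C/CCB1C2CCCC1CCC2 | intermediate
9 | (2E,6E)-9-chloro-2,6-dimethylnona-2,6-dien-1-ol | OC/C(C)=C/CC/C(C)=C/CCCl | intermediate
10 | {(2R,3R)-3-[(3E)-6-chloro-3-methylhex-3-en-1-yl]-2-methyloxiran-2-yl}methanol | OC[C@@]1(C)O[C@@H]1CC/C(C)=C/CCCl | intermediate
11 | tert-butyl({(2R,3R)-3-[(3E)-6-chloro-3-methylhex-3-en-1-yl]-2-methyloxiran-2-yl}methoxy)dimethylsilane | CC(C)(C)[Si](C)(C)OC[C@@]1(C)O[C@@H]1CC/C(C)=C/CCCl | intermediate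
12 | tert-butyl({(2R,3R)-3-[(3E)-6-iodo-3-methylhex-3-en-1-yl]-2-methyloxiran-2-yl}methoxy)dimethylsilane | CC(C)(C)[Si](C)(C)OC[C@@]1(C)O[C@@H]1CC/C(C)=C/CCI | intermediate
13 | but-2-ynoic acid | CC#CC(=O)O | starting material
14 | 2-(trimethylsilyl)ethanol | C[Si](C)(C)CCO | starting material
15 | 2-(trimethylsilyl)ethyl but-2-ynoate | CC#CC(=O)OCC[Si](C)(C)C | intermediate
16 | 2-(2-bromoethyl)-1,3-dioxolane | BrCCC1OCCO1 | starting material
17 | [2-(1,3-dioxolan-2-yl)ethyl]magnesium bromide | Br[Mg]CCC1OCCO1 | intermediate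
18 | [2-(1,3-dioxolan-2-yl)ethyl]copper (as its MgBr2 complex) | [Cu]CCC1OCCO1 | intermediate
19 | 2-(trimethylsilyl)ethyl (2E)-5-(1,3-dioxolan-2-yl)-3-methylpent-2-enoate | C/C(CCC1OCCO1)=C\C(=O)OCC[Si](C)(C)C | intermediate
20 | 2-(trimethylsilyl)ethyl (2E)-3-methyl-6-oxohex-2-enoate | C/C(CCC=O)=C\C(=O)OCC[Si](C)(C)C | intermediate
21 | 2-(trimethylsilyl)ethyl (2E)-7,7-dichloro-3-methylhepta-2,6-dienoate | C/C(CCC=C(Cl)Cl)=C\C(=O)OCC[Si](C)(C)C | intermediate
22 | iodo{(3E)-6-[(2R,3R)-3-({[tert-butyl(dimethyl)silyl]oxy}methyl)-3-methyloxiran-2-yl]-4-methylhex-3-en-1-yl}zinc | CC(C)(C)[Si](C)(C)OC[C@@]1(C)O[C@@H]1CC/C(C)=C/CC[Zn]I | intermediate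
23 | 2-(trimethylsilyl)ethyl (2E,6Z,10E)-13-[(2R,3R)-3-({[tert-butyl(dimethyl)silyl]oxy}methyl)-3-methyloxiran-2-yl]-7-chloro-3,11-dimethyltrideca-2,6,10-trienoate | CC(C)(C)[Si](C)(C)OC[C@@]1(C)O[C@@H]1CC/C(C)=C/CC/C(Cl)=C/CC/C(C)=C/C(=O)OCC[Si](C)(C)C | intermediate
24 | 2-(trimethylsilyl)ethyl (2E,6Z,10E)-13-[(2R,3R)-3-({[tert-butyl(dimethyl)silyl]oxy}methyl)-3-methyloxiran-2-yl]-3,11-dimethyl-7-[(trimethylsilyl)methyl]trideca-2,6,10-trienoate | CC(C)(C)[Si](C)(C)OC[C@@]1(C)O[C@@H]1CC/C(C)=C/CC/C(C[Si](C)(C)C)=C/CC/C(C)=C/C(=O)OCC[Si](C)(C)C | intermediate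
25 | 2-(trimethylsilyl)ethyl (2E)-5-[(1R,4aS,5S,6R,8aS)-5-({[tert-butyl(dimethyl)silyl]oxy}methyl)-6-hydroxy-5,8a-dimethyl-2-methylidenedecahydronaphthalen-1-yl]-3-methylpent-2-enoate | C=C1CC[C@H]2[C@@](C)(CC[C@@H](O)[C@]2(C)CO[Si](C)(C)C(C)(C)C)[C@@H]1CC/C(C)=C/C(=O)OCC[Si](C)(C)C | intermediate
26 | (2Z)-2-methylbut-2-enoic acid (angelic acid) | C/C=C(/C)C(=O)O | starting material
27 | (2Z)-2-methylbut-2-enoic 2,4,6-trichlorobenzoic anhydride | C/C=C(/C)C(=O)OC(=O)c1c(Cl)cc(Cl)cc1Cl | intermediate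
28 | 2-(trimethylsilyl)ethyl (2E)-5-[(1R,4aS,5S,6R,8aS)-5-({[tert-butyl(dimethyl)silyl]oxy}methyl)-5,8a-dimethyl-2-methylidene-6-{[(2Z)-2-methylbut-2-enoyl]oxy}decahydronaphthalen-1-yl]-3-methylpent-2-enoate | C=C1CC[C@H]2[C@@](C)(CC[C@@H](OC(=O)/C(C)=C\C)[C@]2(C)CO[Si](C)(C)C(C)(C)C)[C@@H]1CC/C(C)=C/C(=O)OCC[Si](C)(C)C | intermediate
29 | (2E)-5-[(1R,4aS,5S,6R,8aS)-5-(hydroxymethyl)-5,8a-dimethyl-2-methylidene-6-{[(2Z)-2-methylbut-2-enoyl]oxy}decahydronaphthalen-1-yl]-3-methylpent-2-enoic acid | C=C1CC[C@H]2[C@@](C)(CC[C@@H](OC(=O)/C(C)=C\C)[C@]2(C)CO)[C@@H]1CC/C(C)=C/C(=O)O | target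

**Totals**
Total step count: 17.
Longest linear sequence: 11 steps (steps 1, 2, 5, 6, 7, 8, 13, 14, 15, 16, 17; the branch through steps 3 and 4 is equally long).

**Steps most likely to fail, with fallbacks**

Step 13 (fragment union). The epoxide of 12 may not survive zinc insertion or the zinc salts, and the mono-coupling must stop cleanly after one chlorine. The fallback sets out from 9 and comes back at 23; it installs the epoxide after the union instead of before. Alcohol 9 is silylated (TBSCl, imidazole) to tert-butyl{[(2E,6E)-9-chloro-2,6-dimethylnona-2,6-dien-1-yl]oxy}dimethylsilane F1. Finkelstein exchange gives tert-butyl{[(2E,6E)-9-iodo-2,6-dimethylnona-2,6-dien-1-yl]oxy}dimethylsilane F2. Zinc insertion gives iodo[(3E,7E)-9-{[tert-butyl(dimethyl)silyl]oxy}-4,8-dimethylnona-3,7-dien-1-yl]zinc F3, which now carries no epoxide. Coupling with 21 under PdCl2(DPEphos) gives 2-(trimethylsilyl)ethyl (2E,6Z,10E,14E)-16-{[tert-butyl(dimethyl)silyl]oxy}-7-chloro-3,11,15-trimethylhexadeca-2,6,10,14-tetraenoate F4. HF·pyridine removes only the allylic silyl ether to give 2-(trimethylsilyl)ethyl (2E,6Z,10E,14E)-7-chloro-16-hydroxy-3,11,15-trimethylhexadeca-2,6,10,14-tetraenoate F5. Hydroxyl-directed Sharpless epoxidation with D-(−)-diethyl tartrate touches only the allylic-alcohol alkene and gives 2-(trimethylsilyl)ethyl (2E,6Z,10E)-7-chloro-13-[(2R,3R)-3-(hydroxymethyl)-3-methyloxiran-2-yl]-3,11-dimethyltrideca-2,6,10-trienoate F6, and silylation returns to 23.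

Step 15 (bicyclisation). The CH2OTBS group next to the epoxide slows ionisation, and protodesilylation or partial cyclisation can compete. The fallback sets out from 23 and comes back at 25; it uses the alkenyl chloride itself as terminator and adds the methylene carbon afterwards. Treatment of 23 with MeAlCl2 (or SnCl4) in CH2Cl2 at −78 °C closes both rings, and the chlorine-stabilised C8 cation is hydrolysed on aqueous work-up. This gives the 17-nor-8-ketone 2-(trimethylsilyl)ethyl (2E)-5-[(1S,4aS,5S,6R,8aR)-5-({[tert-butyl(dimethyl)silyl]oxy}methyl)-6-hydroxy-5,8a-dimethyl-2-oxodecahydronaphthalen-1-yl]-3-methylpent-2-enoate F7. It has the same spatial arrangement as 25 (the descriptors at C1 and C8a change only through priority), and the equatorial C9 side chain is also the thermodynamic epimer. Wittig methylenation with Ph3P=CH2 (3 equiv, THF, rt → 50 °C) then gives 25.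

Step 16 (angeloylation). The C3 alcohol is flanked by a quaternary carbon, and forcing conditions risk isomerisation to the tiglate. The fallback sets out from 25 and comes back at 28; it builds the (Z)-alkene on the ester instead of transferring a preformed angeloyl group. DCC/DMAP coupling of 25 with 2-[bis(2,2,2-trifluoroethoxy)phosphoryl]propanoic acid gives 2-(trimethylsilyl)ethyl (2E)-5-[(1R,4aS,5S,6R,8aS)-6-({2-[bis(2,2,2-trifluoroethoxy)phosphoryl]propanoyl}oxy)-5-({[tert-butyl(dimethyl)silyl]oxy}methyl)-5,8a-dimethyl-2-methylidenedecahydronaphthalen-1-yl]-3-methylpent-2-enoate F8 (both epimers at the phosphonate carbon). Still–Gennari olefination (KN(SiMe3)2, 18-crown-6, THF, −78 °C, then acetaldehyde) forms the (Z)-2-methylbut-2-enoate selectively and gives 28.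

**Further compounds**
F1 | step 13 | tert-butyl{[(2E,6E)-9-chloro-2,6-dimethylnona-2,6-dien-1-yl]oxy}dimethylsilane | CC(C)(C)[Si](C)(C)OC/C(C)=C/CC/C(C)=C/CCCl
F2 | step 13 | tert-butyl{[(2E,6E)-9-iodo-2,6-dimethylnona-2,6-dien-1-yl]oxy}dimethylsilane | CC(C)(C)[Si](C)(C)OC/C(C)=C/CC/C(C)=C/CCI
F3 | step 13 | iodo[(3E,7E)-9-{[tert-butyl(dimethyl)silyl]oxy}-4,8-dimethylnona-3,7-dien-1-yl]zinc | CC(C)(C)[Si](C)(C)OC/C(C)=C/CC/C(C)=C/CC[Zn]I
F4 | step 13 | 2-(trimethylsilyl)ethyl (2E,6Z,10E,14E)-16-{[tert-butyl(dimethyl)silyl]oxy}-7-chloro-3,11,15-trimethylhexadeca-2,6,10,14-tetraenoate | CC(C)(C)[Si](C)(C)OC/C(C)=C/CC/C(C)=C/CC/C(Cl)=C/CC/C(C)=C/C(=O)OCC[Si](C)(C)C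
F5 | step 13 | 2-(trimethylsilyl)ethyl (2E,6Z,10E,14E)-7-chloro-16-hydroxy-3,11,15-trimethylhexadeca-2,6,10,14-tetraenoate | OC/C(C)=C/CC/C(C)=C/CC/C(Cl)=C/CC/C(C)=C/C(=O)OCC[Si](C)(C)C
F6 | step 13 | 2-(trimethylsilyl)ethyl (2E,6Z,10E)-7-chloro-13-[(2R,3R)-3-(hydroxymethyl)-3-methyloxiran-2-yl]-3,11-dimethyltrideca-2,6,10-trienoate | OC[C@@]1(C)O[C@@H]1CC/C(C)=C/CC/C(Cl)=C/CC/C(C)=C/C(=O)OCC[Si](C)(C)C
F7 | step 15 | 2-(trimethylsilyl)ethyl (2E)-5-[(1S,4aS,5S,6R,8aR)-5-({[tert-butyl(dimethyl)silyl]oxy}methyl)-6-hydroxy-5,8a-dimethyl-2-oxodecahydronaphthalen-1-yl]-3-methylpent-2-enoate | O=C1CC[C@H]2[C@@](C)(CC[C@@H](O)[C@]2(C)CO[Si](C)(C)C(C)(C)C)[C@@H]1CC/C(C)=C/C(=O)OCC[Si](C)(C)C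
F8 | step 16 | 2-(trimethylsilyl)ethyl (2E)-5-[(1R,4aS,5S,6R,8aS)-6-({2-[bis(2,2,2-trifluoroethoxy)phosphoryl]propanoyl}oxy)-5-({[tert-butyl(dimethyl)silyl]oxy}methyl)-5,8a-dimethyl-2-methylidenedecahydronaphthalen-1-yl]-3-methylpent-2-enoate | C=C1CC[C@H]2[C@@](C)(CC[C@@H](OC(=O)C(C)P(=O)(OCC(F)(F)F)OCC(F)(F)F)[C@]2(C)CO[Si](C)(C)C(C)(C)C)[C@@H]1CC/C(C)=C/C(=O)OCC[Si](C)(C)C
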